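## Retrosynthetic overview

1. The last bond made is the dihydrofuran O–C2. The target goes back to the (S)-epoxide of a 3'-prenyl group, and from there to the unprotected 2',4'-dihydroxy-3'-prenylchalcone that already carries the chromene. The only stereocentre is created in the final flask by epoxidation followed by 5-exo opening with inversion.
2. The enone Cα=Cβ is disconnected to a protecting-group-free Claisen–Schmidt union of 3-prenylresacetophenone and 2,2-dimethylchromene-6-carbaldehyde.
3. The chromene O1–C2 bond comes from oxa-6π closure of an o-quinone methide, itself formed by hydride abstraction from 4-hydroxy-3-prenylbenzaldehyde.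
4. Both o-prenylphenols come from direct aromatic C-prenylation of 4-hydroxybenzaldehyde and 2,4-dihydroxyacetophenone with prenyl bromide.
5. Ring order: the 2H-pyran (chromene) is formed first, on the aldehyde. The (R)-dihydrofuran is formed last, on the complete chalcone.

Assumption: the L-fructose-derived enantiomer of the Shi ketone (ent-Shi ketone, CC1(C)O[C@H]2CO[C@@]3(COC(C)(C)O3)C(=O)[C@H]2O1) is bought as a catalyst and is not counted as a step.

## Route

Step 1
Reactants: 1 4-hydroxybenzaldehyde; 2 prenyl bromide (1-bromo-3-methylbut-2-ene)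
Product: 3 4-hydroxy-3-(3-methylbut-2-en-1-yl)benzaldehyde
Conditions: KOH (1.2 equiv), H2O, 0 °C to rt, 24 h; then dil. HCl
Reagents that add atoms: none
Why: This is an ambident-phenoxide ortho-C-allylation (the chemical counterpart of an aromatic prenyltransferase), in which water solvates the phenoxide oxygen by hydrogen bonding so that the soft allylic bromide is attacked SN2 by the ortho carbon, the two ortho positions are equivalent, the O-prenyl ether by-product is removed by chromatography, and no stereocentre is formed.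

Step 2
Reactants: 3 4-hydroxy-3-(3-methylbut-2-en-1-yl)benzaldehyde
Product: 5 2,2-dimethyl-2H-chromene-6-carbaldehyde, via o-quinone methide 4 (not isolated)
Conditions: DDQ (1.1 equiv), dry toluene, 90 °C, 2 h
Reagents that add atoms: none
Why: This is a DDQ oxidative cyclisation (cyclodehydrogenation) of an o-prenylphenol, in which hydride abstraction from the benzylic/allylic CH2 and loss of the phenolic proton give the vinylogous o-quinone methide 4, which closes by oxa-6π electrocyclisation as in enzymatic chromene formation, while the aldehyde is inert to DDQ and no stereocentre is formed.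

Step 3
Reactants: 6 2,4-dihydroxyacetophenone; 2 prenyl bromide
Product: 7 1-[2,4-dihydroxy-3-(3-methylbut-2-en-1-yl)phenyl]ethan-1-one
Conditions: KOH (2.2 equiv), H2O, 0 °C to rt, 16 h; then dil. HCl
Reagents that add atoms: none
Why: This is an aqueous phenoxide C-allylation (biomimetic aromatic prenylation) in which C3, flanked by both oxygens, is the most nucleophilic carbon of the resorcinolate, so the 3-prenyl isomer is the main C-alkylation product and is separated from the 5-prenyl, O-prenyl and bis-prenyl by-products by chromatography, with no stereocentre formed.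

Step 4
Reactants: 7 1-[2,4-dihydroxy-3-(3-methylbut-2-en-1-yl)phenyl]ethan-1-one; 5 2,2-dimethyl-2H-chromene-6-carbaldehyde
Product: 9 (E)-1-[2,4-dihydroxy-3-(3-methylbut-2-en-1-yl)phenyl]-3-(2,2-dimethyl-2H-chromen-6-yl)prop-2-en-1-one, via aldol adduct 8 (not isolated)
Conditions: 50 % aq. KOH, EtOH, rt, 48 h; then 1 M HCl, 0 °C
Reagents that add atoms: none
Why: This is a Claisen–Schmidt aldol condensation in which the non-enolisable, non-phenolic aldehyde 5 is a good acceptor for the enolate of the phenoxide-bearing ketone (as in the known condensations of 3-prenylresacetophenone with benzaldehydes), E1cB loss of water from 8 removes its transient carbinol centre and gives the thermodynamic E-enone, and the prenyl and chromene olefins are inert to base.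

Step 5
Reactants: 9 (E)-1-[2,4-dihydroxy-3-(3-methylbut-2-en-1-yl)phenyl]-3-(2,2-dimethyl-2H-chromen-6-yl)prop-2-en-1-one
Product: 11 (E)-3-(2,2-dimethyl-2H-chromen-6-yl)-1-[(2R)-4-hydroxy-2-(2-hydroxypropan-2-yl)-2,3-dihydro-1-benzofuran-5-yl]prop-2-en-1-one (target CNP0302034.2), via (S)-epoxide 10 (not isolated)
Conditions: ent-Shi ketone (30 mol %), Oxone (1.2 equiv KHSO5) and K2CO3 added in parallel over 2 h, Bu4NHSO4 (4 mol %), Na2B4O7/Na2EDTA buffer (pH 10.5), MeCN–DMM 1:2, 0 °C; then rt, 3 h
Reagents that add atoms: potassium peroxymonosulfate (active salt of Oxone, its peroxy oxygen is relayed through the chiral dioxirane), [K+].[O-]S(=O)(=O)OO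
Why: This is a Shi asymmetric epoxidation followed by base-mediated 5-exo-tet epoxide opening, in which the L-fructose-derived dioxirane attacks the trisubstituted prenyl olefin through the usual spiro transition state (the D-ketone gives R, so the ent-ketone gives the (S)-epoxide 10, typically >90 % ee for ArCH2CH=CMe2) in preference to the cis-disubstituted, gem-dimethyl-shielded chromene olefin and the electron-poor enone, and the only ionised phenol (4'-O−, the 2'-OH being held in the carbonyl chelate) then attacks the secondary epoxide carbon with clean inversion to set the (R)-configured 2-(2-hydroxypropan-2-yl)dihydrofuran.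

## Compound list

1 | 4-hydroxybenzaldehyde | O=Cc1ccc(O)cc1 | starting material
2 | prenyl bromide (1-bromo-3-methylbut-2-ene) | CC(C)=CCBr | starting material
3 | 4-hydroxy-3-(3-methylbut-2-en-1-yl)benzaldehyde | CC(C)=CCc1cc(C=O)ccc1O | intermediate
4 | (3Z)-3-(3-methylbut-2-en-1-ylidene)-4-oxocyclohexa-1,5-diene-1-carbaldehyde (o-quinone methide, not isolated) | O=CC1=C/C(=C/C=C(C)C)C(=O)C=C1 | intermediate
5 | 2,2-dimethyl-2H-chromene-6-carbaldehyde | CC1(C)C=Cc2cc(C=O)ccc2O1 | intermediate
6 | 2,4-dihydroxyacetophenone | CC(=O)c1ccc(O)cc1O | starting material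
7 | 1-[2,4-dihydroxy-3-(3-methylbut-2-en-1-yl)phenyl]ethan-1-one | CC(=O)c1ccc(O)c(CC=C(C)C)c1O | intermediate
8 | 1-[2,4-dihydroxy-3-(3-methylbut-2-en-1-yl)phenyl]-3-(2,2-dimethyl-2H-chromen-6-yl)-3-hydroxypropan-1-one (racemic aldol adduct, not isolated) | CC(C)=CCc1c(O)ccc(C(=O)CC(O)c2ccc3c(c2)C=CC(C)(C)O3)c1O | intermediate
9 | (E)-1-[2,4-dihydroxy-3-(3-methylbut-2-en-1-yl)phenyl]-3-(2,2-dimethyl-2H-chromen-6-yl)prop-2-en-1-one | CC(C)=CCc1c(O)ccc(C(=O)/C=C/c2ccc3c(c2)C=CC(C)(C)O3)c1O | intermediate
10 | (E)-1-(3-{[(2S)-3,3-dimethyloxiran-2-yl]methyl}-2,4-dihydroxyphenyl)-3-(2,2-dimethyl-2H-chromen-6-yl)prop-2-en-1-one (not isolated) | CC1(C)C=Cc2cc(/C=C/C(=O)c3ccc(O)c(C[C@@H]4OC4(C)C)c3O)ccc2O1 | intermediate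
11 | (E)-3-(2,2-dimethyl-2H-chromen-6-yl)-1-[(2R)-4-hydroxy-2-(2-hydroxypropan-2-yl)-2,3-dihydro-1-benzofuran-5-yl]prop-2-en-1-one | CC1(C)C=Cc2cc(/C=C/C(=O)c3ccc4c(c3O)C[C@H](C(C)(C)O)O4)ccc2O1 | target

## Step count and risks

- Total step count: 5, with no protecting groups.
- Longest linear sequence: 4 steps (1 → 3 → 5 → 9 → 11, that is steps 1, 2, 4 and 5).

**Step 5, most at risk.**
- The dioxirane must choose the prenyl olefin over the chromene C3=C4 bond.
- The phenoxide and enone must survive Oxone at pH 10.5. Possible side reactions are Dakin-type cleavage, nucleophilic enone epoxidation and chalcone–flavanone isomerisation.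
- Fallback: create the stereocentre before any competing olefin is present. The fallback sets out from 7.
- The same ent-Shi conditions convert 7 into 1-(3-{[(2S)-3,3-dimethyloxiran-2-yl]methyl}-2,4-dihydroxyphenyl)ethan-1-one F1.
- F1 closes in the basic medium to 1-[(2R)-4-hydroxy-2-(2-hydroxypropan-2-yl)-2,3-dihydro-1-benzofuran-5-yl]ethan-1-one F2.
- Claisen–Schmidt condensation of F2 with 5 (KOH, EtOH) passes through the β-hydroxy ketone F3 and comes back to the route at 11.

**Step 3.**
- C3, C5, O and double alkylation all compete, so the yield is usually only 25–35 %.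
- Fallback: deliver the prenyl group by a sigmatropic shift instead of an intermolecular alkylation. The fallback sets out from 6.
- The free 4-OH is etherified with 3-chloro-3-methylbut-1-yne (K2CO3, KI, acetone, reflux) to give 1-{2-hydroxy-4-[(2-methylbut-3-yn-2-yl)oxy]phenyl}ethan-1-one F4.
- Lindlar semihydrogenation gives 1-{2-hydroxy-4-[(2-methylbut-3-en-2-yl)oxy]phenyl}ethan-1-one F5.
- Aromatic Claisen rearrangement (PhNEt2, 130–180 °C) goes to the chelation-favoured C3 through 4-acetyl-3-hydroxy-2-(3-methylbut-2-en-1-yl)cyclohexa-3,5-dien-1-one F6.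
- F6 tautomerises, and the fallback comes back to the route at 7.

**Step 1.**
- O-alkylation competes with C-alkylation of an electron-poor phenoxide, so the yield is about 30–40 %.
- Fallback: bring in the C5 unit at the alkyne oxidation level. The fallback sets out from 1.
- Etherification with 3-chloro-3-methylbut-1-yne (K2CO3, KI, acetone) gives 4-[(2-methylbut-3-yn-2-yl)oxy]benzaldehyde F7.
- Heating (PhNEt2, 180 °C) triggers a propargyl Claisen rearrangement to 3-(3-methylbuta-1,2-dien-1-yl)-4-oxocyclohexa-1,5-diene-1-carbaldehyde F8.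
- Enolisation of F8 gives 4-hydroxy-3-(3-methylbuta-1,2-dien-1-yl)benzaldehyde F9.
- A 1,5-hydrogen shift leads to the same quinone methide 4, and its oxa-6π closure comes back to the route at 5. Steps 1 and 2 are both bypassed.

## Further compounds

F1 | step 5 | 1-(3-{[(2S)-3,3-dimethyloxiran-2-yl]methyl}-2,4-dihydroxyphenyl)ethan-1-one | CC(=O)c1ccc(O)c(C[C@@H]2OC2(C)C)c1O
F2 | step 5 | 1-[(2R)-4-hydroxy-2-(2-hydroxypropan-2-yl)-2,3-dihydro-1-benzofuran-5-yl]ethan-1-one | CC(=O)c1ccc2c(c1O)C[C@H](C(C)(C)O)O2
F3 | step 5 | 3-(2,2-dimethyl-2H-chromen-6-yl)-3-hydroxy-1-[(2R)-4-hydroxy-2-(2-hydroxypropan-2-yl)-2,3-dihydro-1-benzofuran-5-yl]propan-1-one (carbinol epimers) | CC1(C)C=Cc2cc(C(O)CC(=O)c3ccc4c(c3O)C[C@H](C(C)(C)O)O4)ccc2O1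
F4 | step 3 | 1-{2-hydroxy-4-[(2-methylbut-3-yn-2-yl)oxy]phenyl}ethan-1-one | CC(=O)c1ccc(OC(C)(C)C#C)cc1O
F5 | step 3 | 1-{2-hydroxy-4-[(2-methylbut-3-en-2-yl)oxy]phenyl}ethan-1-one | CC(=O)c1ccc(OC(C)(C)C=C)cc1O
F6 | step 3 | 4-acetyl-3-hydroxy-2-(3-methylbut-2-en-1-yl)cyclohexa-3,5-dien-1-one (racemic) | CC(=O)C1=C(O)C(CC=C(C)C)C(=O)C=C1
F7 | step 1 | 4-[(2-methylbut-3-yn-2-yl)oxy]benzaldehyde | O=Cc1ccc(OC(C)(C)C#C)cc1
F8 | step 1 | 3-(3-methylbuta-1,2-dien-1-yl)-4-oxocyclohexa-1,5-diene-1-carbaldehyde (racemic) | O=CC1=CC(C=C=C(C)C)C(=O)C=C1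
F9 | step 1 | 4-hydroxy-3-(3-methylbuta-1,2-dien-1-yl)benzaldehyde | CC(C)=C=Cc1cc(C=O)ccc1O
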